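**Strategy**

1. Cuts (numbering along the geranyllinalool chain: C1=C2 vinyl, C3 and C11 ether carbons, C6–C7 epoxide, C10–C15 cyclohexane, Br on C14; the target is 3R,6S,7S,10S,11S,14S): vinyl back to ethynyl; epoxide back to a C6/C7 cyclic carbonate; then Br–C14, C15–C10, O–C11 and carbonate O–C7 are cut and the ring O–C7 bond restored, which gives a tetrahydropyran (O, C3–C7) with OBoc on C6 and a homogeranyl chain on C7; C3–C2 (alkynyl) leads back to a 2,7-dioxabicyclo[2.2.1]heptane ketal, and C4–C5 to 2,3-epoxyfarnesol and an acetone equivalent.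
2. Enabling feature: in the ten-membered ring (O, C3–C11) the epoxide carbon C7 lies four bonds from C11. An oxygen parked on C7 as the tetrahydropyran oxygen therefore reaches a C11 cation through a six-membered transition state, and the neighbouring C6 oxygen can then expel it from C7, the carbon that must finally carry the epoxide oxygen.
3. Forward order: epoxide; C4–C5 bond by hydrazone alkylation; both rings of the bicyclic ketal at once; tetrahydropyran by alkynylative ketal opening; key cascade (cyclohexane closed, tetrahydropyran expanded to the oxecane, cyclic carbonate formed); epoxide re-closed; alkyne reduced to vinyl.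
4. Stereochemistry: C6 and C7 from the Sharpless epoxidation (C7 is inverted twice and the last closure runs with net retention); C3 is relayed from C6 through the ketal; C14 comes from the chiral bromonium-transfer catalyst; C10 and C11 follow from the chair-like anti addition across the E C10=C11 alkene.

Key step: step 10

Remark: the sense of induction of the bromonium-transfer catalyst on this substrate cannot be predicted with certainty; the catalyst enantiomer that gives 14S is assumed to be selected by a trial of both (the two outcomes are diastereomers and easy to tell apart).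

**Route**

Step 1
Reactants: 1 (2E,6E)-farnesol
Product: 2 (2S,3S)-2,3-epoxyfarnesol
Conditions: Ti(OiPr)4 (cat.), L-(+)-diethyl tartrate (cat.), t-BuOOH, 4 Å MS, CH2Cl2, −20 °C
Reagents that add atoms: tert-butyl hydroperoxide, CC(C)(C)OO
Why: Sharpless asymmetric epoxidation touches only the allylic alkene, and the L-(+)-tartrate ligand delivers oxygen to the face of the E allylic alcohol that gives the (2S,3S) epoxide, which sets C6 and C7.

Step 2
Reactants: 2 (2S,3S)-2,3-epoxyfarnesol
Product: 3 (2S,3S)-2,3-epoxyfarnesyl triflate
Conditions: Tf2O, 2,6-lutidine, CH2Cl2, −78 °C; cold work-up, used at once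
Reagents that add atoms: trifluoromethanesulfonic anhydride, O=S(=O)(OS(=O)(=O)C(F)(F)F)C(F)(F)F
Why: O-sulfonylation of the primary alcohol at low temperature leaves the epoxide untouched and gives a leaving group reactive enough for C-alkylation at −78 °C.

Step 3
Reactants: 3 (2S,3S)-2,3-epoxyfarnesyl triflate; 4 acetone N,N-dimethylhydrazone
Product: 5 epoxy hydrazone
Conditions: 4, LiN(iPr)2, THF, 0 °C; then 3, −78 °C
Reagents that add atoms: none
Why: Corey–Enders-type alkylation of the lithiated dimethylhydrazone by the primary triflate forms C4–C5 by SN2 displacement, which at −78 °C is far faster than attack on the epoxide, and azaenolates give clean mono-C-alkylation.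

Step 4
Reactants: 5 epoxy hydrazone
Product: 6 (5S,6S)-5,6-epoxyfarnesylacetone
Conditions: Cu(OAc)2, THF–H2O (pH 7 phosphate buffer), 23 °C
Reagents that add atoms: water, O
Why: cupric-ion-assisted hydrolysis of a dimethylhydrazone at neutral pH releases the methyl ketone without the acid that would open the trisubstituted epoxide.

Step 5
Reactants: 6 (5S,6S)-5,6-epoxyfarnesylacetone
Product: 7 bicyclic ketal
Conditions: BF3·OEt2 (10 mol %), CH2Cl2, −78 °C
Reagents that add atoms: none
Why: Lewis-acid rearrangement of a γ,δ-epoxy ketone to a bicyclic ketal, in which the carbonyl oxygen opens the activated epoxide at the tertiary carbon C7 (6-endo, inversion) and the C6 alkoxide closes on the oxocarbenium carbon C3, so that C6 is retained, C7 inverted and C3 fixed by the bicycle.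

Step 6
Reactants: 8 trimethylsilylacetylene
Product: 9 potassium trifluoro[(trimethylsilyl)ethynyl]borate
Conditions: n-BuLi, THF, −78 °C; B(OMe)3, −78 to −20 °C; aq. KHF2, 0 °C
Reagents that add atoms: trimethyl borate, COB(OC)OC; potassium hydrogen difluoride, [K+].[F-].F
Why: deprotonation, borylation and fluoride exchange is the standard preparation of potassium alkynyltrifluoroborates, and the C–Si bond survives the short cold treatment with KHF2.

Step 7
Reactants: 7 bicyclic ketal; 9 potassium trifluoro[(trimethylsilyl)ethynyl]borate
Product: 10 silylalkynyl tetrahydropyranol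
Conditions: BF3·OEt2, MeCN–CH2Cl2, −40 °C; aq. NaHCO3
Reagents that add atoms: none
Why: BF3 binds the less hindered O6 and ionises the strained C3–O6 bond to a six-membered oxocarbenium ion whose boron-bound C6 oxygen stays pseudoaxial over one face, and the alkynyltrifluoroborate (oxocarbenium alkynylation with an organotrifluoroborate) adds to the other face, which makes the tetrahydropyran and sets C3 with the alkynyl group trans to the C6 hydroxyl.

Step 8
Reactants: 10 silylalkynyl tetrahydropyranol
Product: 11 ethynyl tetrahydropyranol
Conditions: K2CO3, MeOH, 23 °C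
Reagents that add atoms: none
Why: base-mediated protodesilylation of the silylalkyne frees the terminal alkyne and leaves the alcohol, the ring and the alkenes untouched.

Step 9
Reactants: 11 ethynyl tetrahydropyranol
Product: 12 tert-butyl carbonate of 11
Conditions: Boc2O, DMAP (cat.), CH2Cl2, 23 °C
Reagents that add atoms: di-tert-butyl dicarbonate, CC(C)(C)OC(=O)OC(=O)OC(C)(C)C
Why: DMAP-catalysed acylation of the only hydroxyl group installs the internal nucleophile without need for a strong base that would deprotonate the alkyne.

Step 10
Reactants: 12 tert-butyl carbonate of 11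
Product: 14 ethynyl oxecane carbonate, via tricyclic oxonium ion 13 (not isolated)
Conditions: NBS, chiral 3,3'-diaryl-BINOL-derived thiophosphoramide (10 mol %), toluene–CH2Cl2, −78 to −40 °C
Reagents that add atoms: N-bromosuccinimide, O=C1CCC(=O)N1Br
Why: Proposed new method: bromonium transfer from the catalyst-bound NBS to the terminal C14=C15 alkene triggers a chair-like cation–olefin closure (C15–C10) that leaves a tertiary cation on C11; the tetrahydropyran oxygen on C7 captures it through a six-membered transition state to give the cis-fused oxonium ion 13, and the carbonyl oxygen of the equatorial C6 carbonate, anti-periplanar to the O–C7 bond, displaces the oxonium at C7 with loss of isobutene. The closest known reactions are the bromonium-induced ring expansion of tetrahydrofurans and tetrahydropyrans through bicyclic oxonium ions opened by a pendant tert-butyl carbonate, oxygen-terminated bromonium polyene cyclisations, and Lewis-base-catalysed enantioselective bromocyclisation of polyenes. Ring closures: the cyclohexane by 6-endo attack of C10=C11 on the bromonium carbon C15 with bromine equatorial, the transient oxane by capture of C11 by the ring oxygen, the cyclic carbonate by 5-exo-tet substitution at C7, and the ten-membered ring by cleavage of the O–C7 bond shared by the two six-membered rings of 13, not by macrocyclisation. Stereocentres: C14 (S) is set by the chiral catalyst, C10 and C11 follow from the chair and anti addition across the E alkene, and C7 is inverted by the backside attack of the C6 carbonate while C3 and C6 are carried through. The step needs Br+ on the terminal alkene (the most accessible one, the ethynyl group being far less nucleophilic) and cleavage of O–C7 instead of O–C3 or O–C11; the anti-periplanar carbonate and the cation-destabilising ethynyl group on C3 secure the latter, and carbonate formation pays for the strain of the medium ring.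

Step 11
Reactants: 14 ethynyl oxecane carbonate
Product: 15 ethynyl oxecane diol
Conditions: K2CO3, MeOH, 23 °C
Reagents that add atoms: none
Why: transesterification of the cyclic carbonate with methanol breaks only C(=O)–O bonds, so the diol keeps the configuration of C6 and C7, and the equatorial neopentyl-type bromide is not displaced.

Step 12
Reactants: 15 ethynyl oxecane diol
Product: 18 ethynyl epoxide, via cyclic orthoacetate 16 (not isolated), via bromohydrin acetate 17 (not isolated)
Conditions: MeC(OMe)3, PPTS (cat.), CH2Cl2, 23 °C; AcBr, CH2Cl2, 0 °C; K2CO3, MeOH, 23 °C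
Reagents that add atoms: none
Why: one-pot diol-to-epoxide conversion through the cyclic orthoacetate (Kolb–Sharpless procedure), in which bromide opens the acetoxonium ion with inversion at C6 and the C7 alkoxide freed by acetate methanolysis displaces that bromide with a second inversion, so both centres end with net retention (the regioisomeric bromo acetate would converge on the same epoxide).

Step 13
Reactants: 18 ethynyl epoxide
Product: 19 target CNP0243863.1
Conditions: H2 (1 atm), Lindlar catalyst (Pd/CaCO3 poisoned with Pb(OAc)2), quinoline, EtOAc, 23 °C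
Reagents that add atoms: none
Why: Lindlar semi-hydrogenation of a terminal alkyne stops at the alkene and does not touch the alkyl bromide, the epoxide or the ethers.

**Compound list**

1 | (2E,6E)-farnesol | CC(C)=CCC/C(C)=C/CC/C(C)=C/CO | starting material
2 | (2S,3S)-2,3-epoxyfarnesol | OC[C@@H]1O[C@@]1(C)CC/C=C(C)/CCC=C(C)C | intermediate
3 | (2S,3S)-2,3-epoxyfarnesyl triflate | O=S(=O)(OC[C@@H]1O[C@@]1(C)CC/C=C(C)/CCC=C(C)C)C(F)(F)F | intermediate
4 | acetone N,N-dimethylhydrazone | CC(C)=NN(C)C | starting material
5 | epoxy hydrazone (N,N-dimethylhydrazone of 6) | CN(C)N=C(C)CC[C@@H]1O[C@@]1(C)CC/C=C(C)/CCC=C(C)C | intermediate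
6 | (5S,6S)-5,6-epoxyfarnesylacetone, (5S,6S,9E)-5,6-epoxy-6,10,14-trimethylpentadeca-9,13-dien-2-one | CC(=O)CC[C@@H]1O[C@@]1(C)CC/C=C(C)/CCC=C(C)C | intermediate
7 | bicyclic ketal, (1S,3R,4S)-1,3-dimethyl-3-[(3E)-4,8-dimethylnona-3,7-dien-1-yl]-2,7-dioxabicyclo[2.2.1]heptane | C[C@]12CC[C@H](O1)[C@@](C)(CC/C=C(C)/CCC=C(C)C)O2 | intermediate
8 | trimethylsilylacetylene | C#C[Si](C)(C)C | starting material
9 | potassium trifluoro[(trimethylsilyl)ethynyl]borate | C[Si](C)(C)C#C[B-](F)(F)F.[K+] | intermediate
10 | silylalkynyl tetrahydropyranol, (2R,3S,6R)-2,6-dimethyl-2-[(3E)-4,8-dimethylnona-3,7-dien-1-yl]-6-[(trimethylsilyl)ethynyl]oxan-3-ol | C[Si](C)(C)C#C[C@@]1(C)CC[C@H](O)[C@@](C)(CC/C=C(C)/CCC=C(C)C)O1 | intermediate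
11 | ethynyl tetrahydropyranol, (2R,3S,6R)-6-ethynyl-2,6-dimethyl-2-[(3E)-4,8-dimethylnona-3,7-dien-1-yl]oxan-3-ol | C#C[C@@]1(C)CC[C@H](O)[C@@](C)(CC/C=C(C)/CCC=C(C)C)O1 | intermediate
12 | tert-butyl carbonate of 11 (OBoc on the ring carbon next to the quaternary centre that bears the chain) | C#C[C@@]1(C)CC[C@H](OC(=O)OC(C)(C)C)[C@@](C)(CC/C=C(C)/CCC=C(C)C)O1 | intermediate
13 | tricyclic oxonium ion (oxygen bonded to C3, C7 and C11; bromocyclohexane trans-fused to an oxane that is cis-fused to the tetrahydropyran) | C#C[C@@]1(C)CC[C@H](OC(=O)OC(C)(C)C)[C@@]2(C)CC[C@H]3C(C)(C)[C@@H](Br)CC[C@]3(C)[O+]12 | intermediate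
14 | ethynyl oxecane carbonate, (3R,6S,7S,10S,11S,14S): oxecane O/C3–C11 fused at C10–C11 to the bromocyclohexane, cyclic carbonate across C6/C7, ethynyl and methyl on C3 | C#C[C@@]1(C)CC[C@@H]2OC(=O)O[C@@]2(C)CC[C@H]3C(C)(C)[C@@H](Br)CC[C@]3(C)O1 | intermediate
15 | ethynyl oxecane diol, (3R,6S,7S,10S,11S,14S)-6,7-diol | C#C[C@@]1(C)CC[C@H](O)[C@@](C)(O)CC[C@H]2C(C)(C)[C@@H](Br)CC[C@]2(C)O1 | intermediate
16 | cyclic orthoacetate of 15 (2-methoxy-2-methyl-1,3-dioxolane across C6/C7, mixture at the orthoester carbon) | C#C[C@@]1(C)CC[C@@H]2OC(C)(OC)O[C@@]2(C)CC[C@H]3C(C)(C)[C@@H](Br)CC[C@]3(C)O1 | intermediate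
17 | bromohydrin acetate, (6R,7S)-6-bromo 7-acetate | C#C[C@@]1(C)CC[C@@H](Br)[C@@](C)(OC(C)=O)CC[C@H]2C(C)(C)[C@@H](Br)CC[C@]2(C)O1 | intermediate
18 | ethynyl epoxide (ethynyl analogue of the target, trans C6–C7 epoxide) | C#C[C@@]1(C)CC[C@@H]2O[C@@]2(C)CC[C@H]3C(C)(C)[C@@H](Br)CC[C@]3(C)O1 | intermediate
19 | target CNP0243863.1 | C=C[C@@]1(C)CC[C@@H]2O[C@@]2(C)CC[C@H]2C(C)(C)[C@@H](Br)CC[C@]2(C)O1 | target

**Step count and weak points**

Total steps: 13. Longest linear sequence: 12 steps (1 to 19 through steps 1–5 and 7–13); step 6 is a one-step side branch.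

Step 10 (Proposed new method). What may go wrong: loss of a proton from the C11 cation before the hindered, weakly nucleophilic ring oxygen captures it; bromonium formation at the C10=C11 alkene; or delivery of bromine to the wrong face of the terminal alkene. Fallback with known chemistry, setting out from ketal 7 and coming back at the target 19: the two halves of the cascade are run separately, each in the form in which it is known. Ketal 7 is cyclised with the same NBS/catalyst system. The ketal oxygen on C7 terminates the chair cyclisation, as acetal oxygens do in halonium cyclisations, and the oxonium ion sheds the ketal carbon as a five-membered oxocarbenium ion, so that aqueous work-up gives the bromo-oxadecalin hydroxy ketone F1 (in equilibrium with its lactol). Wittig reaction with Ph3P=CHCH3 gives the 2-butenyl alcohol F2 (E/Z mixture, of no consequence because that carbon loses its stereocentre later), and Boc2O/DMAP gives the carbonate F3. Et2SBr·SbCl5Br in MeNO2 then effects the established bromonium-induced ring expansion: the oxane oxygen attacks the tertiary carbon C3 of the bromonium ion (six-membered ring, larger group equatorial), and the carbonate opens the oxonium ion at C7 with inversion to the ten-membered bromoethyl carbonate F4. DBU in hot toluene removes HBr from the 1-bromoethyl group (the equatorial ring bromide has no anti-periplanar hydrogen) to give the vinyl carbonate F5. K2CO3 in MeOH gives the vinyl diol F6, and the orthoacetate/AcBr/K2CO3 sequence of step 12, through the vinyl orthoacetate F7 and the vinyl bromohydrin acetate F8, closes the epoxide and gives 19 directly, so that step 13 is not needed.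

Step 7. What may go wrong: ionisation of the other ketal bond (C3–O7), which leads into the tetrahydrofuran series; capture of the oxocarbenium ion by the C10=C11 alkene (Prins closure); or attack of the alkynyl group syn to O6. Fallback, setting out from triflate 3 and coming back at 10: the two C3 substituents change roles, so that the alkynyl group is in place before the ketal is made and the methyl group is delivered from aluminium with retention. Triflate 3 alkylates the lithium enolate of N-acetylmorpholine to give the epoxy morpholine amide F9; lithium trimethylsilylacetylide converts the amide into the epoxy ynone F10; BF3·OEt2 rearranges it, as in step 5, to the alkynyl ketal F11. Me3Al then binds the less hindered O6, the C3–O6 bond ionises within the ion pair, and a methyl group passes from the aluminate to the face that O6 leaves. The methyl group therefore ends cis to the C6 hydroxyl and the alkynyl group trans, which is 10.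

Step 5. What may go wrong: entry of the carbonyl oxygen at the secondary carbon C6 (5-exo) in competition with C7, which would give the mirror-image ketal and erode enantiomeric purity without any change in constitution. Fallback, setting out from triflate 3 and coming back at 7: the tertiary C–O bond is made by water before any carbonyl group is present, and the ketal is then formed without breaking a C–O bond at C6 or C7. Lithiated 1-(trimethylsilyl)propyne is alkylated by 3 to give the epoxy silylalkyne F12. HClO4 (cat.) in THF–H2O opens the epoxide at the tertiary carbon with inversion to the silylalkynyl diol F13, and K2CO3 in MeOH gives the alkynyl diol F14. AuCl(PPh3)/AgOTf (cat.) in CH2Cl2 adds both hydroxyl groups to the internal alkyne carbon and gives 7.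

Further compounds
F1 | step 10 | bromo-oxadecalin hydroxy ketone, 5-hydroxy-5-(6-bromo-2,5,5,8a-tetramethyloctahydro-2H-chromen-2-yl)pentan-2-one, configuration as in the SMILES | CC(=O)CC[C@H](O)[C@@]1(C)CC[C@H]2C(C)(C)[C@@H](Br)CC[C@]2(C)O1
F2 | step 10 | 2-butenyl alcohol, 1-(6-bromo-2,5,5,8a-tetramethyloctahydro-2H-chromen-2-yl)-4-methylhex-4-en-1-ol, E/Z mixture | CC=C(C)CC[C@H](O)[C@@]1(C)CC[C@H]2C(C)(C)[C@@H](Br)CC[C@]2(C)O1
F3 | step 10 | tert-butyl carbonate of F2 | CC=C(C)CC[C@H](OC(=O)OC(C)(C)C)[C@@]1(C)CC[C@H]2C(C)(C)[C@@H](Br)CC[C@]2(C)O1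
F4 | step 10 | bromoethyl carbonate, analogue of 14 with a 1-bromoethyl group on C3 in place of ethynyl | CC(Br)[C@@]1(C)CC[C@@H]2OC(=O)O[C@@]2(C)CC[C@H]3C(C)(C)[C@@H](Br)CC[C@]3(C)O1
F5 | step 10 | vinyl carbonate, vinyl analogue of 14 | C=C[C@@]1(C)CC[C@@H]2OC(=O)O[C@@]2(C)CC[C@H]3C(C)(C)[C@@H](Br)CC[C@]3(C)O1
F6 | step 10 | vinyl diol, vinyl analogue of 15 | C=C[C@@]1(C)CC[C@H](O)[C@@](C)(O)CC[C@H]2C(C)(C)[C@@H](Br)CC[C@]2(C)O1
F7 | step 10 | vinyl orthoacetate, vinyl analogue of 16 | C=C[C@@]1(C)CC[C@@H]2OC(C)(OC)O[C@@]2(C)CC[C@H]3C(C)(C)[C@@H](Br)CC[C@]3(C)O1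
F8 | step 10 | vinyl bromohydrin acetate, vinyl analogue of 17 | C=C[C@@]1(C)CC[C@@H](Br)[C@@](C)(OC(C)=O)CC[C@H]2C(C)(C)[C@@H](Br)CC[C@]2(C)O1
F9 | step 7 | epoxy morpholine amide, morpholide of (4S,5S,8E)-4,5-epoxy-5,9,13-trimethyltetradeca-8,12-dienoic acid | O=C(CC[C@@H]1O[C@@]1(C)CC/C=C(C)/CCC=C(C)C)N1CCOCC1
F10 | step 7 | epoxy ynone, (6S,7S,10E)-6,7-epoxy-7,11,15-trimethyl-1-(trimethylsilyl)hexadeca-10,14-dien-1-yn-3-one | C[Si](C)(C)C#CC(=O)CC[C@@H]1O[C@@]1(C)CC/C=C(C)/CCC=C(C)C
F11 | step 7 | alkynyl ketal, analogue of 7 with (trimethylsilyl)ethynyl in place of the methyl group on the ketal carbon | C[Si](C)(C)C#C[C@]12CC[C@H](O1)[C@@](C)(CC/C=C(C)/CCC=C(C)C)O2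
F12 | step 5 | epoxy silylalkyne, (5S,6S,9E)-5,6-epoxy-6,10,14-trimethyl-1-(trimethylsilyl)pentadeca-9,13-dien-1-yne | C[Si](C)(C)C#CCC[C@@H]1O[C@@]1(C)CC/C=C(C)/CCC=C(C)C
F13 | step 5 | silylalkynyl diol, (5S,6R,9E)-6,10,14-trimethyl-1-(trimethylsilyl)pentadeca-9,13-dien-1-yne-5,6-diol | C[Si](C)(C)C#CCC[C@H](O)[C@](C)(O)CC/C=C(C)/CCC=C(C)C
F14 | step 5 | alkynyl diol, (5S,6R,9E)-6,10,14-trimethylpentadeca-9,13-dien-1-yne-5,6-diol | C#CCC[C@H](O)[C@](C)(O)CC/C=C(C)/CCC=C(C)C
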